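(The constants stand for no real mixture; the result is computed.)

I started from four neighbours: alder, oak, cedar and maple hold the same charges and differ in how D and G meet the catalyst. I reckoned cedar, where both stand from the start.

| setting | alder | oak | cedar | maple |
|---|---|---|---|---|
| D | 0.25 M | 0.25 M (fed, over 20.0 min) | 0.25 M | 0.25 M |
| G | 0.950 equiv (fed, over 20.0 min) | 0.950 equiv | 0.950 equiv | 0.950 equiv |
| Q | 1.2 mol% | 1.2 mol% | 1.2 mol% | 1.2 mol% |
| time | 20 min | 20 min | 20 min |  |
| remark | all but G at the start; G goes in evenly over 20.0 min, the run ends at 20 min | a stirred flask in which D is dosed at a steady rate over 20.0 min without added volume, worked up at 20 min | a closed flask charged with all of it at once and left for 20 min | a single well-mixed tank run continuously and read at steady state, 20 min in it on average |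

    G.E → Q + J (k1 = 0.14 s⁻¹)
    D.Q → E (k2 = 0.16 s⁻¹)
    D + Q → D.Q (k3 = 0.66 L mol⁻¹ s⁻¹)
    G + E → G.E (k4 = 1.0 L mol⁻¹ s⁻¹)
    Q → Z (k5 = 4.5 × 10⁻⁷ s⁻¹)

- the stated concentrations are those of everything mixed, before any reaction; amounts are the same in each set-up
- the feed brings no volume worth counting
- run time (alder): 20 min

- the set-up with the highest amount of J at the outlet or at the end, in percent of the D put in ("none" if the first two lie within 2 percentage points) (alder / oak / cedar / maple / none)
- amount of J at the outlet or at the end, in percent of the D put in, alder
- amount of J at the outlet or at the end, in percent of the D put in, oak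
- amount of J at the outlet or at the end, in percent of the D put in, cedar
- amount of J at the outlet or at the end, in percent of the D put in, maple

Q takes D, D.Q becomes E, E takes G, and G.E gives J and returns Q, so each J costs one round. The step from Q to Z is far slower than the step from D.Q to E (4.5 × 10⁻⁷ s⁻¹ against 0.16 s⁻¹), so I dropped it. I carried the round time, the inverse of the turnover frequency: the sum of the mean waits at the four steps, each the reciprocal of its constant, times concentration where a partner is needed. Its two first-order waits total 13.4 s. With 0.00300 M of catalyst, J forms at catalyst over round time.

The bench rule treats the round as zero order in D and G. That gives 107% of the D as J in 20 min, more than the charge holds. The rule's border is where the two bimolecular waits equal the first-order ones, with [G] = [D]: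

[D] = 0.188 M

Cedar starts at 1.33 times that border, and its first round time is 23.7 s, longer than the first-order waits. So I integrated the rate with [G] = [D]:

13.4 s × ( 0.25 M − [D] + 0.188 M × ln(0.25 M/[D]) ) = 0.00300 M × t

Half of the D is consumed at 19.0 min, earlier than 20 min. The remaining time at the round time of that point brings J to 52.2%. This leans high, since G is charged at less than D.

The forecast named cedar: cedar 51%, maple 44.5%, alder 38% and oak 36.5%. Its ground was that “turnover is fastest when both D and G are high from the start”. Its cedar figure stood below mine.

Cedar gave 51.0%, the highest, against 38.5% for alder and 35.9% for oak. The forecast's choice held at 20 min, but cedar's lead over these two went with more time: at 200 min alder gave 95.0%, oak 95.0% and cedar 95.0%, which lie within the margin of 2 percentage points. Cedar's end readings, 48.2% of D and 46% of G, give a round time of 35.1 s against 23.7 s. The wait on D is 35.8% of it, and Q stood at 35.8%. Maple's 0.138 M of D and 0.127 M of G give 32.3 s, so 20 min on average predicts 44.6%, and maple gave 44.1%.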